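Slowness is not what stops these flasks: noon stands at 15% product after 50.0 s and at 15% after 120 s, with 86% of its substrate still there.

| flask | substrate | partner | free catalyst | remark | time |
|---|---|---|---|---|---|
| noon | 40 mM | 0.48 equiv | 2.5 mol% | run made earlier |  |
| spring | 40 mM | 3.4 equiv | 2.5 mol% | run made earlier |  |
| autumn | 40 mM | 2.5 equiv | 1.7 mol% | run made earlier |  |
| theta | 40 mM | 2.50 equiv | 0.6 mol% |  | 4.0 min |
| zeta | 25 mM | 3.80 equiv | 2.5 mol% |  | 4.0 min |
| epsilon | 40 mM | 2.50 equiv | 2.5 mol% |  | 4.0 min |
| delta | 10 mM | 0.830 equiv | 2.5 mol% |  | 4.0 min |

| run | time / s | product / % | substrate / % |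
|---|---|---|---|
| noon | 10.0 | 10 | 91 |
| noon | 20.0 | 11 | 86 |
| noon | 50.0 | 15 | 87 |
| noon | 120 | 15 | 86 |
| spring | 10.0 | 32 | 69 |
| spring | 20.0 | 53 | 45 |
| spring | 50.0 | 72 | 28 |
| spring | 120 | 76 | 27 |
| autumn | 30.0 | 37 | 62 |
| autumn | 60.0 | 43 | 58 |
| autumn | 90.0 | 46 | 55 |
| autumn | 120 | 46 | 49 |

(standard deviation of a reading: 2 percentage points)



- ranking by amount of product, in percent of the substrate charged, from high to low, at 4.0 min (theta / zeta / epsilon / delta)
- the amount of product, in percent of the substrate charged of the flask you put first, at 4.0 min
- the amount of product, in percent of the substrate charged of the flask you put last, at 4.0 min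

So I keep a ledger of partner, which I take as the limiting reagent, because spring, with more of it at the same loading, climbs to 76%. By my assumption each mole charged has two exits, like a tank with two outlets: through the catalyst it makes one mole of product, and through a first-order side loss it makes none. The catalyst outlet widens with c(free catalyst), so the even split is the natural zero of the scale.

Noon books 15% of substrate against 0.48 equiv of partner, a share of 31.2% at c(free catalyst) = 1.00 mM. Reckoned from that reading, 2.20 mM is c(even), the c(free catalyst) at which partner leaves evenly by both exits. The share at any other c(free catalyst) is then c(free catalyst)/(c(free catalyst) + c(even)).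

Spring's share is 22.4%, lower than noon's, so I keep the rule for lean charges. Delta is lean: at 0.250 mM its share is 10.2%, which gives 8.47% product, with noon's scatter of 2 percentage points inside it. Rich charges I scale by spring's share over noon's, 0.715, as those two runs stand at the same c(free catalyst). Theta then reckons at 17.6%, above delta, so delta is my last flask. Epsilon reckons at 55.9% and zeta, with its richer charge but lower c(free catalyst), at 60.1%. So I put zeta first and epsilon second, on a gap of 4.2 points against a scatter of 2 points.

The forecast, holding that “the catalyst is dying”, gives epsilon > zeta > theta > delta, with 60% first and 2.2% last, lower than my figure for delta, and it differs from my order by putting epsilon ahead of zeta.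

The flasks give epsilon > zeta > theta > delta, with 60.1% first and 8.09% last.

    catalyst intermediate C → free catalyst + product (k = 37.9 s⁻¹)
    catalyst intermediate B → catalyst intermediate C (k = 28.4 s⁻¹)
    substrate + catalyst intermediate A ⇌ catalyst intermediate B (K = 18.0 M⁻¹, k = 118 M⁻¹ s⁻¹)
    partner + free catalyst → catalyst intermediate A (k = 30.2 M⁻¹ s⁻¹)
    partner → decomposed reagent (k = 0.0619 s⁻¹)

The books of delta close at 4.00 min with partner at 0% of its charge and decomposed reagent at 7.49 mM, which is 90.2% of the partner charged; c(even) puts the side exit's share at 89.8%.

On the neighbour with 2.5 mM of substrate and delta's equivalents and loading, c(free catalyst) is 0.0625 mM, so c(even) gives a share of 2.76% and 2.29% product; the flask gives 2.23%.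

Readings and results were generated by integration on assumed constants; the scatter is artificial.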